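**Retrosynthetic overview**
1. The first-choice disconnection, C3–H bromination of 5,6-dibromoindole, is not used, and that indole is never made on the main route.
2. Key step: the C3–Br bond of 6 comes from ipso-bromodecarboxylation of 5,6-dibromoindole-3-carboxylic acid 4, so CO2H is exchanged directly for Br.
3. Acid 4 comes from methyl ester 2 by saponification.
4. Ester 2 comes from methyl indole-3-carboxylate 1 by double C–H bromination. The ester blocks C3, deactivates C2 and directs bromine to C5 and C6.
5. No ring is formed. Both rings of the indole are bought intact in 1, and all three C–Br bonds are made on that core.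

Assumption: the target has no stereocentre and is achiral, so the "single enantiomer" request is met by the constitution alone; Br2, NaOH and NBS are treated as reagents and are not numbered.

**Step 1**
Reactants: 1 methyl 1H-indole-3-carboxylate
Product: 2 methyl 5,6-dibromo-1H-indole-3-carboxylate
Conditions: Br2 (2.2 equiv), AcOH, rt, 48–72 h; filter the precipitate, recrystallise
Reagents that add atoms: bromine, BrBr
Why: Electrophilic aromatic bromination (SEAr): the C3 ester occupies the normal site of attack and, as the acceptor of a vinylogous carbamate, switches off C2, so both brominations go to the benzo ring at C5 and C6, the 5- and 6-monobromides converge on the same dibromide, and this regiochemical outcome is established for this very substrate; no stereocentre is formed.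

**Step 2**
Reactants: 2 methyl 5,6-dibromo-1H-indole-3-carboxylate
Product: 4 5,6-dibromo-1H-indole-3-carboxylic acid, via sodium 5,6-dibromo-1H-indole-3-carboxylate 3 (not isolated)
Conditions: NaOH (6 equiv), MeOH/THF/H2O, 65 °C, 16–24 h; then 1 M HCl, 0 °C, to pH 3, filter
Reagents that add atoms: sodium hydroxide, [Na+].[OH-]
Why: Saponification (BAc2 ester hydrolysis): hydroxide adds to the sluggish vinylogous-carbamate ester on heating, the carboxylate salt 3 cannot decarboxylate, the aryl bromides on the electron-rich ring are inert to SNAr, and cold acidification only to pH 3 precipitates 4 before acid-catalysed protodecarboxylation can start.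

**Step 3** (key step)
Reactants: 4 5,6-dibromo-1H-indole-3-carboxylic acid
Product: 6 3,5,6-tribromo-1H-indole, via 3,5,6-tribromo-3H-indole-3-carboxylic acid 5 (not isolated)
Conditions: NBS (1.0 equiv, portionwise), LiOAc (10 mol %), DMF, −10 °C → rt, dark, 1–2 h; pour into ice-water, filter, store cold and dark
Reagents that add atoms: N-bromosuccinimide, O=C1CCC(=O)N1Br
Why: Electrophilic ipso-bromodecarboxylation (ionic, catalytic-Hunsdiecker-type halodecarboxylation of an electron-rich heteroaryl acid): Br+ attacks the enamine carbon C3 because only ipso attack gives an N-stabilised iminium (attack at C2 would place the charge next to the carboxyl), and the resulting 3H-indole 5 is a β-imino acid that loses CO2 at once to restore aromaticity, so the bromine lands exactly where the carboxyl sat, and the racemic C3 centre of 5 is destroyed, leaving no stereocentre.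

**Compound list**
1 | methyl 1H-indole-3-carboxylate | COC(=O)c1c[nH]c2ccccc12 | starting material
2 | methyl 5,6-dibromo-1H-indole-3-carboxylate | COC(=O)c1c[nH]c2cc(Br)c(Br)cc12 | intermediate
3 | sodium 5,6-dibromo-1H-indole-3-carboxylate (not isolated) | [Na+].[O-]C(=O)c1c[nH]c2cc(Br)c(Br)cc12 | intermediate
4 | 5,6-dibromo-1H-indole-3-carboxylic acid | OC(=O)c1c[nH]c2cc(Br)c(Br)cc12 | intermediate
5 | 3,5,6-tribromo-3H-indole-3-carboxylic acid (not isolated, racemic at C3, transient) | OC(=O)C1(Br)C=Nc2cc(Br)c(Br)cc12 | intermediate
6 | 3,5,6-tribromo-1H-indole | Brc1cc2[nH]cc(Br)c2cc1Br | target

**Total step count:** 3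
**Longest linear sequence:** 3

**Steps most likely to fail**

Step 3 carries the highest risk. Ipso attack may be slow on a ring that already carries two bromines. The product may take up a second bromine at C2, or oxindole-type products may form. The fallback separates the two events. It sets out from 4, which is protodecarboxylated under silver catalysis (Ag2CO3 10 mol %, AcOH 5 mol %, DMSO, 120 °C) to 5,6-dibromo-1H-indole F3. Ordinary C3–H bromination of that compound (NBS 1.0 equiv, DMF, 0 °C) comes back to the route at 6.

Step 2 is next. The ester is a vinylogous carbamate and becomes still less electrophilic once the N–H is deprotonated. Hydrolysis may therefore stall, and long heating or a careless acidic work-up may cost the carboxyl group. The fallback gives up acyl attack in favour of O–alkyl cleavage. It sets out from 2, where TMSI (1.5 equiv, MeCN, 60 °C) attacks the methyl carbon by SN2 to give trimethylsilyl 5,6-dibromo-1H-indole-3-carboxylate F2. Cold water at about pH 4 hydrolyses this silyl ester, and the fallback comes back to the route at 4.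

Step 1 carries the lowest risk. The concern is a mixture of mono-, di- and tribromides that is hard to separate, including some C2 bromination. The fallback overshoots and then corrects. It sets out from 1, which is brominated exhaustively (Br2 3.5 equiv, NaOAc, AcOH, 50 °C) to the single, crystalline methyl 2,5,6-tribromo-1H-indole-3-carboxylate F1. A site-selective palladium-catalysed transfer hydrodebromination follows (Pd(PPh3)4 5 mol %, HCO2Na 1.1 equiv, DMF, 80 °C). It should remove only the C2 bromine, because oxidative addition is fastest at this most electron-poor, β-bromoacrylate-type C–Br bond. The fallback comes back to the route at 2.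

**Further compounds**
F1 | step 1 | methyl 2,5,6-tribromo-1H-indole-3-carboxylate | COC(=O)c1c(Br)[nH]c2cc(Br)c(Br)cc12
F2 | step 2 | trimethylsilyl 5,6-dibromo-1H-indole-3-carboxylate | C[Si](C)(C)OC(=O)c1c[nH]c2cc(Br)c(Br)cc12
F3 | step 3 | 5,6-dibromo-1H-indole | Brc1cc2cc[nH]c2cc1Br
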